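At late times the split of the intermediate in this flask is a two-way affair, as your hunch had it: the first nucleophile decays with a half-life of 9.9 min, shorter than the 50 min of the run.

substrate 0.20 M; first nucleophile 1.50 equiv; second nucleophile 2.50 equiv; time 50 min

    substrate → intermediate (k1 = 0.015 /min)
    first nucleophile + intermediate → target (k2 = 62 /M/min)
    second nucleophile + intermediate → other capture product (k3 = 48 /M/min)
    intermediate → solvolysis product (k4 = 28 /min)
    first nucleophile → decomposed reagent (k5 = 0.070 /min)

- the reaction counts as stopped when no species that holds the substrate changes by six tenths of a point or more over the second half of the time
- run time (flask): 50 min

* the state of affairs at 50 min: stopped, and by what, or still going (it is still moving / forward and back rates have come level / all of the substrate has reacted / the first nucleophile has run out first / the second nucleophile has run out first)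
* conversion of substrate at 50 min
* amount of target at 50 min, in percent of the substrate charged
* amount of solvolysis product at 50 min, in percent of the substrate charged

The quick number comes in three steps. [second nucleophile] starts at 0.500 M, more than the substrate charge, so capture is close to pseudo-first-order in the intermediate. With [second nucleophile] as charged and the first nucleophile left out, the intermediate is lost at 52.0 /min, far above the 0.015 /min of the substrate, so it stays a trace and the first step is rate-limiting. Conversion is therefore 52.8%. Over the second half of the run the substrate still falls by 21 percentage points, so this flask is still moving.

Dividing the rate of solvolysis by the rate of capture by the second nucleophile cancels [intermediate] and time. What remains is the partition ratio, the solvolysis constant over the capture constant times [second nucleophile], 1.17. Dividing the rate of target formation by the decay rate of the first nucleophile also removes time. With substrate held at its charge, this gives target 6.55%. The remaining conversion splits by the partition ratio, so solvolysis product comes to 24.9%.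

The forecast reads it is still moving, with conversion 52.8%, target 5% and solvolysis product 26.3%, and says the intermediate “simply partitions according to its capture rates”. The simulation gives it is still moving, with conversion 52.8%, target 5.13% and solvolysis product 26.2%.

In this flask, solvolysis uses the intermediate 1.2 times as fast as capture by the second nucleophile at 9.19 min, and the two products stand in a ratio of 1.22 at 50.0 min, against a partition ratio of 1.17. In the neighbouring flask with 0.34 M of substrate, equivalents and time held, [second nucleophile] starts at 0.850 M, the partition ratio drops to 0.686, and the readings of 19.5% solvolysis product and 26.9% other capture product give 0.725.

(The numbers are invented.)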